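**Remark (assumptions):** the target has no stereocentre; the hindered C3'–C8'' axis is carried without control of its sense, the carbinol and flavanone centres formed on the way are racemic and are erased later, and 1-(benzyloxy)-4-ethynylbenzene (19) and 4-(benzyloxy)benzaldehyde are taken as commercial.

## Retrosynthetic overview

1. Numbering: unit 1 is rings A and C with ring B (C1'–C6'); unit 2 is rings D and E (doubly primed) with ring F (triply primed). The strategy rests on ring D, a phloroglucinol ring whose C8'' carries ring B between the oxygens on C7'' and C8a'' (a 2-aryl-resorcinol pattern).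
2. Ring C is formed last: O1–C2 and C2–C3 go back through a 2'-hydroxychalcone to the ring B aldehyde 27 and dibenzylated phloroacetophenone 29.
3. Ring E is formed before it: O1''–C2'' and C4''–C4a'' go back to an o-hydroxyaryl ynone, made by ortho-formylation at C4a'' of the ring D phenol and addition of arylacetylene 19 (ring F).
4. Ring D is formed first: benzannulation of 3-(benzyloxy)cyclobutenone 11 with ring B siloxyalkyne 9 forms C8a''–C8'', C6''–C7'' and C4a''–C8a'' and leaves only the C8a'' hydroxyl free.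
5. Alkyne 9 comes from 5-iodovanillin (methylation, acetal, Sonogashira coupling, acetylide oxidation, O-silylation). Order of ring formation: D, E, C.

Key step: step 7

## Route

Step 1
Reactants: 1 5-iodovanillin
Product: 2 3-iodo-4,5-dimethoxybenzaldehyde
Conditions: MeI, K2CO3, DMF, rt
Reagents that add atoms: iodomethane (CI)
Why: Williamson ether synthesis; the acidic phenol, flanked by iodine and para to the formyl group, is methylated cleanly on oxygen.

Step 2
Reactants: 2 3-iodo-4,5-dimethoxybenzaldehyde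
Product: 3 2-(3-iodo-4,5-dimethoxyphenyl)-1,3-dioxolane
Conditions: ethylene glycol, p-TsOH·H2O (cat.), toluene, reflux, Dean–Stark
Reagents that add atoms: ethylene glycol (OCCO)
Why: Acid-catalysed acetalisation with azeotropic removal of water masks the aldehyde as a dioxolane that withstands the organolithium, peroxide and thermal steps ahead.

Step 3
Reactants: 3 2-(3-iodo-4,5-dimethoxyphenyl)-1,3-dioxolane; 4 trimethylsilylacetylene
Product: 5 2-[3,4-dimethoxy-5-(trimethylsilylethynyl)phenyl]-1,3-dioxolane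
Conditions: PdCl2(PPh3)2 (2 mol%), CuI (4 mol%), Et3N, THF, 50 °C
Reagents that add atoms: none
Why: Sonogashira coupling of an aryl iodide runs under mild conditions even next to a methoxy group, and the acetal is inert to the amine base.

Step 4
Reactants: 5 2-[3,4-dimethoxy-5-(trimethylsilylethynyl)phenyl]-1,3-dioxolane
Product: 6 2-(3-ethynyl-4,5-dimethoxyphenyl)-1,3-dioxolane
Conditions: K2CO3 (cat.), MeOH, rt
Reagents that add atoms: none
Why: Methoxide-catalysed protodesilylation of the alkynyl silane frees the terminal alkyne without touching the acetal.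

Step 5
Reactants: 6 2-(3-ethynyl-4,5-dimethoxyphenyl)-1,3-dioxolane
Product: 9 2-[3,4-dimethoxy-5-(triisopropylsilyloxyethynyl)phenyl]-1,3-dioxolane, via lithium acetylide 7 (not isolated), via lithium ynolate 8 (not isolated)
Conditions: LiHMDS, THF, –78 °C; LiOOt-Bu (from t-BuOOH and LiHMDS, THF, –78 °C), –78 → 0 °C; TIPSOTf (1.05 equiv), –78 °C; rapid filtration through Et3N-deactivated silica
Reagents that add atoms: tert-butyl hydroperoxide, used as its lithium salt (CC(C)(C)OO); triisopropylsilyl trifluoromethanesulfonate (CC(C)[Si](OS(=O)(=O)C(F)(F)F)(C(C)C)C(C)C)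
Why: Electrophilic oxygenation of a lithium acetylide by lithium tert-butyl peroxide (Julia-type acetylide oxidation) gives the ynolate, which the bulky silyl triflate captures on oxygen, and the acetal is safe as long as no excess triflate remains.

Step 6
Reactants: 10 3-ethoxycyclobut-2-en-1-one
Product: 11 3-(benzyloxy)cyclobut-2-en-1-one
Conditions: BnOH (1.2 equiv), PPTS (cat.), toluene, 35 °C, reduced pressure (EtOH removed)
Reagents that add atoms: benzyl alcohol (OCc1ccccc1)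
Why: Acid-catalysed transetherification of a vinylogous ester by addition–elimination at C3, the same reactivity by which this ethyl ether is hydrolysed to cyclobutane-1,3-dione, driven by removal of ethanol and run below the temperature of ring opening.

Step 7
Reactants: 11 3-(benzyloxy)cyclobut-2-en-1-one (1.5 equiv); 9 2-[3,4-dimethoxy-5-(triisopropylsilyloxyethynyl)phenyl]-1,3-dioxolane
Product: 16 5-(benzyloxy)-2-[5-(1,3-dioxolan-2-yl)-2,3-dimethoxyphenyl]-3-(triisopropylsilyloxy)phenol, via vinylketene 12 (not isolated), via vinylcyclobutenone 13 (not isolated), via dienylketene 14 (not isolated), via cyclohexadienone 15 (not isolated)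
Conditions: toluene (0.5 M), 80 °C then 110 °C, sealed tube, Ar
Reagents that add atoms: none
Why: Thermal 4π-electrocyclic opening of 11 gives vinylketene 12, whose carbonyl carbon is attacked by the nucleophilic, aryl-bearing carbon of the siloxyalkyne in a [2+2] cycloaddition to give vinylcyclobutenone 13; a second 4π opening gives dienylketene 14, which cyclises to dienone 15 and tautomerises to phenol 16. The closest known reaction is the Danheiser benzannulation of cyclobutenones with triisopropylsiloxyalkynes to resorcinol monosilyl ethers, applied here to a new pairing of a 3-alkoxycyclobutenone and a hindered aryl siloxyalkyne. Ring D closes by thermal 6π-electrocyclisation, which joins the ketene carbon C8a'' to the vinyl terminus C4a'', and aromatisation makes the cascade irreversible. The product has no stereocentre, and the single centre of 13 is lost on ring opening. The selectivity needed is the orientation of the ketene–alkyne [2+2] step, and the oxygen-polarised alkyne secures it: its ring B-bearing carbon bonds to the ketene carbonyl carbon, so C8'' ends between the free C8a'' hydroxyl and the C7'' silyl ether. No metal has to insert at the crowded C8'' position, and the acetal and the ethers are untouched by the pericyclic sequence.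

Step 8
Reactants: 16 5-(benzyloxy)-2-[5-(1,3-dioxolan-2-yl)-2,3-dimethoxyphenyl]-3-(triisopropylsilyloxy)phenol
Product: 18 6-(benzyloxy)-3-[5-(1,3-dioxolan-2-yl)-2,3-dimethoxyphenyl]-2-hydroxy-4-(triisopropylsilyloxy)benzaldehyde, via salicyl alcohol 17 (not isolated)
Conditions: MgCl2 (anhydrous), Et3N, (CH2O)n, MeCN, reflux; pH 5 buffer work-up
Reagents that add atoms: paraformaldehyde, as formaldehyde (C=O)
Why: Magnesium-phenoxide-directed ortho-formylation (Casnati–Skattebøl reaction) delivers formaldehyde within the chelate to C4a'', the only free carbon ortho to the hydroxyl, and the hydroxymethyl compound 17 is oxidised to the aldehyde by hydride transfer to a second formaldehyde.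

Step 9
Reactants: 18 6-(benzyloxy)-3-[5-(1,3-dioxolan-2-yl)-2,3-dimethoxyphenyl]-2-hydroxy-4-(triisopropylsilyloxy)benzaldehyde; 19 1-(benzyloxy)-4-ethynylbenzene (3 equiv)
Product: 21 1-{6-(benzyloxy)-3-[5-(1,3-dioxolan-2-yl)-2,3-dimethoxyphenyl]-2-hydroxy-4-(triisopropylsilyloxy)phenyl}-3-[4-(benzyloxy)phenyl]prop-2-yn-1-ol (racemic), via lithium arylacetylide 20 (not isolated)
Conditions: 19, n-BuLi, THF, –78 °C; then 18, –78 → 0 °C; aq. NH4Cl
Reagents that add atoms: none
Why: 1,2-Addition of a lithium acetylide to an aldehyde, in which the first equivalent deprotonates the chelated phenol and the excess adds to the carbonyl; the racemic carbinol centre is erased in step 10.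

Step 10
Reactants: 21 the propargylic alcohol
Product: 22 1-{6-(benzyloxy)-3-[5-(1,3-dioxolan-2-yl)-2,3-dimethoxyphenyl]-2-hydroxy-4-(triisopropylsilyloxy)phenyl}-3-[4-(benzyloxy)phenyl]prop-2-yn-1-one
Conditions: MnO2 (activated, excess), CH2Cl2, rt
Reagents that add atoms: none
Why: MnO2 oxidation is selective for the doubly activated (benzylic and propargylic) alcohol and leaves the hindered phenol, the acetal and the silyl ether alone.

Step 11
Reactants: 22 the o-hydroxyaryl ynone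
Product: 24 5-(benzyloxy)-2-[4-(benzyloxy)phenyl]-8-[5-(1,3-dioxolan-2-yl)-2,3-dimethoxyphenyl]-7-(triisopropylsilyloxy)-4H-chromen-4-one, via β-enaminone 23 (not isolated)
Conditions: Et2NH (excess), EtOH, rt → 70 °C
Reagents that add atoms: none
Why: Amine-mediated cyclisation of an o-hydroxyaryl ynone to a flavone: conjugate addition of Et2NH gives enaminone 23, and addition–elimination by the C8a'' hydroxyl at the β-carbon closes ring E in the 6-endo sense, which avoids the 5-exo aurone pathway.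

Step 12
Reactants: 24 the 7''-silyloxy flavone
Product: 26 5,7-bis(benzyloxy)-2-[4-(benzyloxy)phenyl]-8-[5-(1,3-dioxolan-2-yl)-2,3-dimethoxyphenyl]-4H-chromen-4-one, via caesium phenoxide 25 (not isolated)
Conditions: CsF, BnBr, DMF, rt
Reagents that add atoms: benzyl bromide (BrCc1ccccc1)
Why: One-pot fluoride desilylation and Williamson benzylation of the resulting phenoxide 25 puts all phenols under one protecting group before the basic and oxidative steps; any phenol set free early in step 11 converges to the same ether.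

Step 13
Reactants: 26 the tribenzyl flavone acetal
Product: 27 3-{5,7-bis(benzyloxy)-2-[4-(benzyloxy)phenyl]-4-oxo-4H-chromen-8-yl}-4,5-dimethoxybenzaldehyde
Conditions: 1 M HCl, THF, rt
Reagents that add atoms: water (O)
Why: Acid-catalysed acetal hydrolysis frees the ring B aldehyde; benzyl ethers, methyl ethers and the flavone are stable to dilute acid.

Step 14
Reactants: 28 2',4',6'-trihydroxyacetophenone
Product: 29 1-[2,4-bis(benzyloxy)-6-hydroxyphenyl]ethan-1-one
Conditions: BnBr (2.1 equiv), K2CO3, DMF, rt → 60 °C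
Reagents that add atoms: benzyl bromide (BrCc1ccccc1)
Why: Williamson etherification stops at the dibenzyl ether because the hydroxyl hydrogen-bonded to the acetyl group is much less nucleophilic than the other two.

Step 15
Reactants: 27 the ring B aldehyde; 29 1-[2,4-bis(benzyloxy)-6-hydroxyphenyl]ethan-1-one
Product: 30 (E)-1-[2,4-bis(benzyloxy)-6-hydroxyphenyl]-3-(3-{5,7-bis(benzyloxy)-2-[4-(benzyloxy)phenyl]-4-oxo-4H-chromen-8-yl}-4,5-dimethoxyphenyl)prop-2-en-1-one
Conditions: KOH (50% aq.), EtOH/THF, rt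
Reagents that add atoms: none
Why: Claisen–Schmidt condensation (aldol addition, then E1cB dehydration) gives the conjugated (E)-chalcone as the thermodynamically favoured alkene, and the non-enolisable aldehyde 27 can only act as the electrophile.

Step 16
Reactants: 30 the 2'-hydroxychalcone
Product: 32 5,7-bis(benzyloxy)-8-{5-[5,7-bis(benzyloxy)-4-oxo-4H-chromen-2-yl]-2,3-dimethoxyphenyl}-2-[4-(benzyloxy)phenyl]-4H-chromen-4-one, via flavanone 31 (not isolated)
Conditions: I2 (10 mol%), DMSO, 120 °C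
Reagents that add atoms: none
Why: Iodine-catalysed oxidative cyclisation of a 2'-hydroxychalcone: oxa-Michael closure of ring C gives flavanone 31, α-iodination and loss of HI give the flavone, and DMSO reoxidises HI to I2.

Step 17
Reactants: 32 the pentabenzyl biflavone
Product: 33 5'-methoxybilobetin
Conditions: H2 (1 atm), 10% Pd/C, THF/MeOH, rt
Reagents that add atoms: none
Why: Catalytic hydrogenolysis cleaves the five benzyl aryl ethers, leaves the two methyl ethers intact, and at 1 atm and rt should not reduce the flavone C2–C3 double bonds, which are part of vinylogous esters.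

## Compound list

1 | 5-iodovanillin | COc1cc(C=O)cc(I)c1O | starting material
2 | 3-iodo-4,5-dimethoxybenzaldehyde | COc1cc(C=O)cc(I)c1OC | intermediate
3 | 2-(3-iodo-4,5-dimethoxyphenyl)-1,3-dioxolane | COc1cc(C2OCCO2)cc(I)c1OC | intermediate
4 | trimethylsilylacetylene | C#C[Si](C)(C)C | starting material
5 | 2-[3,4-dimethoxy-5-(trimethylsilylethynyl)phenyl]-1,3-dioxolane | COc1cc(C2OCCO2)cc(C#C[Si](C)(C)C)c1OC | intermediate
6 | 2-(3-ethynyl-4,5-dimethoxyphenyl)-1,3-dioxolane | COc1cc(C2OCCO2)cc(C#C)c1OC | intermediate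
7 | lithium acetylide of 6 | COc1cc(C2OCCO2)cc(C#[C-])c1OC.[Li+] | intermediate (not isolated)
8 | lithium 2-[5-(1,3-dioxolan-2-yl)-2,3-dimethoxyphenyl]ethynolate | COc1cc(C2OCCO2)cc(C#C[O-])c1OC.[Li+] | intermediate (not isolated)
9 | 2-[3,4-dimethoxy-5-(triisopropylsilyloxyethynyl)phenyl]-1,3-dioxolane | COc1cc(C2OCCO2)cc(C#CO[Si](C(C)C)(C(C)C)C(C)C)c1OC | intermediate
10 | 3-ethoxycyclobut-2-en-1-one | CCOC1=CC(=O)C1 | starting material
11 | 3-(benzyloxy)cyclobut-2-en-1-one | O=C1C=C(OCc2ccccc2)C1 | intermediate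
12 | 3-(benzyloxy)buta-1,3-dien-1-one (vinylketene) | C=C(OCc1ccccc1)C=C=O | intermediate (not isolated)
13 | 4-[1-(benzyloxy)ethenyl]-2-[5-(1,3-dioxolan-2-yl)-2,3-dimethoxyphenyl]-3-(triisopropylsilyloxy)cyclobut-2-en-1-one (racemic) | O=C1C(c2cc(C3OCCO3)cc(OC)c2OC)=C(O[Si](C(C)C)(C(C)C)C(C)C)C1C(=C)OCc1ccccc1 | intermediate (not isolated)
14 | 5-(benzyloxy)-2-[5-(1,3-dioxolan-2-yl)-2,3-dimethoxyphenyl]-3-(triisopropylsilyloxy)hexa-1,3,5-trien-1-one (dienylketene, ketene and alkoxyvinyl groups cis on the central double bond) | O=C=C(c1cc(C2OCCO2)cc(OC)c1OC)/C(O[Si](C(C)C)(C(C)C)C(C)C)=C\C(=C)OCc1ccccc1 | intermediate (not isolated)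
15 | 5-(benzyloxy)-2-[5-(1,3-dioxolan-2-yl)-2,3-dimethoxyphenyl]-3-(triisopropylsilyloxy)cyclohexa-2,4-dien-1-one | O=C1CC(OCc2ccccc2)=CC(O[Si](C(C)C)(C(C)C)C(C)C)=C1c1cc(C2OCCO2)cc(OC)c1OC | intermediate (not isolated)
16 | 5-(benzyloxy)-2-[5-(1,3-dioxolan-2-yl)-2,3-dimethoxyphenyl]-3-(triisopropylsilyloxy)phenol | Oc1cc(OCc2ccccc2)cc(O[Si](C(C)C)(C(C)C)C(C)C)c1-c1cc(C2OCCO2)cc(OC)c1OC | intermediate
17 | 5-(benzyloxy)-2-[5-(1,3-dioxolan-2-yl)-2,3-dimethoxyphenyl]-6-(hydroxymethyl)-3-(triisopropylsilyloxy)phenol (as its magnesium chelate) | OCc1c(O)c(-c2cc(C3OCCO3)cc(OC)c2OC)c(O[Si](C(C)C)(C(C)C)C(C)C)cc1OCc1ccccc1 | intermediate (not isolated)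
18 | 6-(benzyloxy)-3-[5-(1,3-dioxolan-2-yl)-2,3-dimethoxyphenyl]-2-hydroxy-4-(triisopropylsilyloxy)benzaldehyde | O=Cc1c(O)c(-c2cc(C3OCCO3)cc(OC)c2OC)c(O[Si](C(C)C)(C(C)C)C(C)C)cc1OCc1ccccc1 | intermediate
19 | 1-(benzyloxy)-4-ethynylbenzene | C#Cc1ccc(OCc2ccccc2)cc1 | starting material
20 | lithium [4-(benzyloxy)phenyl]acetylide | [Li+].[C-]#Cc1ccc(OCc2ccccc2)cc1 | intermediate (not isolated)
21 | 1-{6-(benzyloxy)-3-[5-(1,3-dioxolan-2-yl)-2,3-dimethoxyphenyl]-2-hydroxy-4-(triisopropylsilyloxy)phenyl}-3-[4-(benzyloxy)phenyl]prop-2-yn-1-ol (racemic) | OC(C#Cc1ccc(OCc2ccccc2)cc1)c1c(O)c(-c2cc(C3OCCO3)cc(OC)c2OC)c(O[Si](C(C)C)(C(C)C)C(C)C)cc1OCc1ccccc1 | intermediate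
22 | 1-{6-(benzyloxy)-3-[5-(1,3-dioxolan-2-yl)-2,3-dimethoxyphenyl]-2-hydroxy-4-(triisopropylsilyloxy)phenyl}-3-[4-(benzyloxy)phenyl]prop-2-yn-1-one | O=C(C#Cc1ccc(OCc2ccccc2)cc1)c1c(O)c(-c2cc(C3OCCO3)cc(OC)c2OC)c(O[Si](C(C)C)(C(C)C)C(C)C)cc1OCc1ccccc1 | intermediate
23 | 1-{6-(benzyloxy)-3-[5-(1,3-dioxolan-2-yl)-2,3-dimethoxyphenyl]-2-hydroxy-4-(triisopropylsilyloxy)phenyl}-3-[4-(benzyloxy)phenyl]-3-(diethylamino)prop-2-en-1-one (either alkene geometry) | CCN(CC)C(=CC(=O)c1c(O)c(-c2cc(C3OCCO3)cc(OC)c2OC)c(O[Si](C(C)C)(C(C)C)C(C)C)cc1OCc1ccccc1)c1ccc(OCc2ccccc2)cc1 | intermediate (not isolated)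
24 | 5-(benzyloxy)-2-[4-(benzyloxy)phenyl]-8-[5-(1,3-dioxolan-2-yl)-2,3-dimethoxyphenyl]-7-(triisopropylsilyloxy)-4H-chromen-4-one | O=c1cc(-c2ccc(OCc3ccccc3)cc2)oc2c(-c3cc(C4OCCO4)cc(OC)c3OC)c(O[Si](C(C)C)(C(C)C)C(C)C)cc(OCc3ccccc3)c12 | intermediate
25 | caesium 5-(benzyloxy)-2-[4-(benzyloxy)phenyl]-8-[5-(1,3-dioxolan-2-yl)-2,3-dimethoxyphenyl]-4-oxo-4H-chromen-7-olate | O=c1cc(-c2ccc(OCc3ccccc3)cc2)oc2c(-c3cc(C4OCCO4)cc(OC)c3OC)c([O-])cc(OCc3ccccc3)c12.[Cs+] | intermediate (not isolated)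
26 | 5,7-bis(benzyloxy)-2-[4-(benzyloxy)phenyl]-8-[5-(1,3-dioxolan-2-yl)-2,3-dimethoxyphenyl]-4H-chromen-4-one | O=c1cc(-c2ccc(OCc3ccccc3)cc2)oc2c(-c3cc(C4OCCO4)cc(OC)c3OC)c(OCc3ccccc3)cc(OCc3ccccc3)c12 | intermediate
27 | 3-{5,7-bis(benzyloxy)-2-[4-(benzyloxy)phenyl]-4-oxo-4H-chromen-8-yl}-4,5-dimethoxybenzaldehyde | O=Cc1cc(OC)c(OC)c(-c2c(OCc3ccccc3)cc(OCc3ccccc3)c3c(=O)cc(-c4ccc(OCc5ccccc5)cc4)oc23)c1 | intermediate
28 | 2',4',6'-trihydroxyacetophenone | CC(=O)c1c(O)cc(O)cc1O | starting material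
29 | 1-[2,4-bis(benzyloxy)-6-hydroxyphenyl]ethan-1-one | CC(=O)c1c(O)cc(OCc2ccccc2)cc1OCc1ccccc1 | intermediate
30 | (E)-1-[2,4-bis(benzyloxy)-6-hydroxyphenyl]-3-(3-{5,7-bis(benzyloxy)-2-[4-(benzyloxy)phenyl]-4-oxo-4H-chromen-8-yl}-4,5-dimethoxyphenyl)prop-2-en-1-one | O=C(/C=C/c1cc(OC)c(OC)c(-c2c(OCc3ccccc3)cc(OCc3ccccc3)c3c(=O)cc(-c4ccc(OCc5ccccc5)cc4)oc23)c1)c1c(O)cc(OCc2ccccc2)cc1OCc1ccccc1 | intermediate
31 | 5,7-bis(benzyloxy)-2-(3-{5,7-bis(benzyloxy)-2-[4-(benzyloxy)phenyl]-4-oxo-4H-chromen-8-yl}-4,5-dimethoxyphenyl)chroman-4-one (racemic) | O=C1CC(c2cc(OC)c(OC)c(-c3c(OCc4ccccc4)cc(OCc4ccccc4)c4c(=O)cc(-c5ccc(OCc6ccccc6)cc5)oc34)c2)Oc2cc(OCc3ccccc3)cc(OCc3ccccc3)c12 | intermediate (not isolated)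
32 | 5,7-bis(benzyloxy)-8-{5-[5,7-bis(benzyloxy)-4-oxo-4H-chromen-2-yl]-2,3-dimethoxyphenyl}-2-[4-(benzyloxy)phenyl]-4H-chromen-4-one | O=c1cc(-c2cc(OC)c(OC)c(-c3c(OCc4ccccc4)cc(OCc4ccccc4)c4c(=O)cc(-c5ccc(OCc6ccccc6)cc5)oc34)c2)oc2cc(OCc3ccccc3)cc(OCc3ccccc3)c12 | intermediate
33 | 5'-methoxybilobetin | COc1cc(-c2cc(=O)c3c(O)cc(O)cc3o2)cc(-c2c(O)cc(O)c3c(=O)cc(-c4ccc(O)cc4)oc23)c1OC | target

## Step count

Total steps: 17. Longest linear sequence: 15 (steps 1–5, 7–13, 15–17).

## Steps most likely to fail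

**Step 7 (benzannulation).** The vinylketene may dimerise or polymerise faster than it is captured by the hindered, ortho-substituted siloxyalkyne. The siloxyalkyne may also rearrange or hydrolyse on heating, and the product phenol may be acylated by further ketene.

Fallback: the C3'–C8'' bond is made by cross-coupling, with ring D taken from phloroglucinol. From iodide 3, Miyaura borylation (B2pin2, PdCl2(dppf), KOAc, dioxane, 80 °C) should give 2-[5-(1,3-dioxolan-2-yl)-2,3-dimethoxyphenyl]-4,4,5,5-tetramethyl-1,3,2-dioxaborolane F1. Acetophenone 29 and commercial 4-(benzyloxy)benzaldehyde are condensed (KOH, EtOH, rt) to (E)-1-[2,4-bis(benzyloxy)-6-hydroxyphenyl]-3-[4-(benzyloxy)phenyl]prop-2-en-1-one F2. F2 is cyclised (I2 cat., DMSO, 120 °C) to 5,7-bis(benzyloxy)-2-[4-(benzyloxy)phenyl]-4H-chromen-4-one F3. F3 is iodinated at C8 (I2, CF3CO2Ag, CH2Cl2, rt) to 5,7-bis(benzyloxy)-2-[4-(benzyloxy)phenyl]-8-iodo-4H-chromen-4-one F4. Suzuki–Miyaura coupling of F4 with F1 (Pd(PPh3)4, K2CO3, DMF/H2O, 90 °C) comes back to the route at 26, ready for step 13.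

**Step 5 (siloxyalkyne formation).** Oxygen transfer to the hindered acetylide may be incomplete. Silylation may take place on carbon to give a silylketene, excess silyl triflate may open the dioxolane, and the siloxyalkyne may hydrolyse on silica.

Fallback: the ynolate is made by ester homologation instead of acetylide oxidation. From iodide 3, palladium-catalysed methoxycarbonylation (Pd(OAc)2, dppf, CO 1 atm, MeOH, Et3N, DMF, 70 °C) should give methyl 5-(1,3-dioxolan-2-yl)-2,3-dimethoxybenzoate F5. Kowalski homologation (CH2Br2, LiTMP, THF, –78 °C; LiHMDS; then n-BuLi, –78 → 25 °C) passes through the lithium enolate of 2,2-dibromo-1-[5-(1,3-dioxolan-2-yl)-2,3-dimethoxyphenyl]ethan-1-one F6. Bromine–lithium exchange and a 1,2-aryl shift then give the same lithium ynolate 8. O-silylation with TIPSCl, which leaves no Lewis-acidic triflate, comes back to the route at 9.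

**Step 16 (I2/DMSO closure of ring C).** The HI formed at 120 °C may cleave benzyl ethers, above all the one peri to the carbonyl. The electron-rich rings may be iodinated, and the reaction may stall at the flavanone.

Fallback: ring C is closed by a Baker–Venkataraman sequence with no iodine present. From aldehyde 27, Pinnick oxidation (NaClO2, NaH2PO4, 2-methyl-2-butene, t-BuOH/THF/H2O) should give 3-{5,7-bis(benzyloxy)-2-[4-(benzyloxy)phenyl]-4-oxo-4H-chromen-8-yl}-4,5-dimethoxybenzoic acid F7. Esterification with the phenol of 29 (EDC·HCl, DMAP, CH2Cl2) gives the 2-acetyl-3,5-bis(benzyloxy)phenyl ester F8. Baker–Venkataraman rearrangement (KOH, pyridine, 50 °C) gives 1-[2,4-bis(benzyloxy)-6-hydroxyphenyl]-3-(3-{5,7-bis(benzyloxy)-2-[4-(benzyloxy)phenyl]-4-oxo-4H-chromen-8-yl}-4,5-dimethoxyphenyl)propane-1,3-dione F9. Cyclodehydration (p-TsOH, toluene, 80 °C) comes back to the route at 32.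

## Further compounds

F1 | step 7 | 2-[5-(1,3-dioxolan-2-yl)-2,3-dimethoxyphenyl]-4,4,5,5-tetramethyl-1,3,2-dioxaborolane | COc1cc(C2OCCO2)cc(B2OC(C)(C)C(C)(C)O2)c1OC
F2 | step 7 | (E)-1-[2,4-bis(benzyloxy)-6-hydroxyphenyl]-3-[4-(benzyloxy)phenyl]prop-2-en-1-one | O=C(/C=C/c1ccc(OCc2ccccc2)cc1)c1c(O)cc(OCc2ccccc2)cc1OCc1ccccc1
F3 | step 7 | 5,7-bis(benzyloxy)-2-[4-(benzyloxy)phenyl]-4H-chromen-4-one | O=c1cc(-c2ccc(OCc3ccccc3)cc2)oc2cc(OCc3ccccc3)cc(OCc3ccccc3)c12
F4 | step 7 | 5,7-bis(benzyloxy)-2-[4-(benzyloxy)phenyl]-8-iodo-4H-chromen-4-one | O=c1cc(-c2ccc(OCc3ccccc3)cc2)oc2c(I)c(OCc3ccccc3)cc(OCc3ccccc3)c12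
F5 | step 5 | methyl 5-(1,3-dioxolan-2-yl)-2,3-dimethoxybenzoate | COC(=O)c1cc(C2OCCO2)cc(OC)c1OC
F6 | step 5 | 2,2-dibromo-1-[5-(1,3-dioxolan-2-yl)-2,3-dimethoxyphenyl]ethan-1-one (formed as its lithium enolate) | O=C(C(Br)Br)c1cc(C2OCCO2)cc(OC)c1OC
F7 | step 16 | 3-{5,7-bis(benzyloxy)-2-[4-(benzyloxy)phenyl]-4-oxo-4H-chromen-8-yl}-4,5-dimethoxybenzoic acid | OC(=O)c1cc(OC)c(OC)c(-c2c(OCc3ccccc3)cc(OCc3ccccc3)c3c(=O)cc(-c4ccc(OCc5ccccc5)cc4)oc23)c1
F8 | step 16 | 2-acetyl-3,5-bis(benzyloxy)phenyl 3-{5,7-bis(benzyloxy)-2-[4-(benzyloxy)phenyl]-4-oxo-4H-chromen-8-yl}-4,5-dimethoxybenzoate | CC(=O)c1c(OC(=O)c2cc(OC)c(OC)c(-c3c(OCc4ccccc4)cc(OCc4ccccc4)c4c(=O)cc(-c5ccc(OCc6ccccc6)cc5)oc34)c2)cc(OCc2ccccc2)cc1OCc1ccccc1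
F9 | step 16 | 1-[2,4-bis(benzyloxy)-6-hydroxyphenyl]-3-(3-{5,7-bis(benzyloxy)-2-[4-(benzyloxy)phenyl]-4-oxo-4H-chromen-8-yl}-4,5-dimethoxyphenyl)propane-1,3-dione | O=C(CC(=O)c1cc(OC)c(OC)c(-c2c(OCc3ccccc3)cc(OCc3ccccc3)c3c(=O)cc(-c4ccc(OCc5ccccc5)cc4)oc23)c1)c1c(O)cc(OCc2ccccc2)cc1OCc1ccccc1
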